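**Strategy.** Each outer ring B is disconnected across C4'–C5' and C2'–C3'. The run C2'–C1'–C6'–C5' (carrying the bridge methylene at C1', the methoxy group at C6' and the methyl group at C5') is the silyl ketene acetal diene of a C2-alkylated 3-oxopentanoate, and C3'–C4' is a 1-alkoxyhex-1-yn-3-one that delivers the butyryl group and the C4' oxygen. A single two-directional [4+2] annulation with loss of methanol builds both hexasubstituted rings B on a tribenzylated ring A that carries two diene arms at C3 and C5 and is still unsubstituted at C1. Butyrylation of C1 and one global ether cleavage finish the synthesis.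

Key step: step 9

Remark on the design (C4' oxygen): it is carried as an isopropyl ether, because once the C2' phenol chelates the C3' ketone a primary alkyl ether at C4' loses carbonyl-assisted cleavage and cannot be told apart from the C6' methyl ether, whereas BCl3 ionises a secondary ether and spares methyl ethers.

Remark on the design (arms): they are attached by condensation and reduction at a dialdehyde, because a 2,4,6-trialkoxybenzylic halide would ionise and self-alkylate at the free C1 of ring A.

Remark on isomers: the alkylidene, keto ester, enol ether, diene and cycloadduct intermediates are mixtures of geometric isomers or labile diastereomers; all of these elements vanish on aromatisation, so one isomer or none is drawn.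

**Route**

Step 1
Reactants: 1 trichloroethylene, 2 propan-2-ol
Product: 5 (E)-1,2-dichloro-1-(propan-2-yloxy)ethene, via potassium propan-2-olate 3 (not isolated), via dichloroacetylene 4 (not isolated)
Conditions: KH, THF, 0 °C → rt; then 1, −50 °C → rt
Reagents that add atoms: none
Why: Base-induced dehydrochlorination of trichloroethylene gives dichloroacetylene, to which the alkoxide adds in anti fashion (elimination–addition route to 1,2-dichlorovinyl ethers), which sets the E geometry.

Step 2
Reactants: 5 (E)-1,2-dichloro-1-(propan-2-yloxy)ethene, 6 butanal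
Product: 8 1-(propan-2-yloxy)hex-1-yn-3-ol (racemic), via lithium isopropoxyacetylide 7 (not isolated)
Conditions: n-BuLi (2.1 equiv), THF, −78 → −40 °C; then 6, −78 °C; H2O
Reagents that add atoms: none
Why: Two equivalents of n-BuLi effect dehydrochlorination and chlorine–lithium exchange to the lithium alkoxyacetylide, which adds 1,2 to the aldehyde (acetylide addition); the carbinol centre is formed racemic and is removed in step 3.

Step 3
Reactants: 8 1-(propan-2-yloxy)hex-1-yn-3-ol
Product: 9 1-(propan-2-yloxy)hex-1-yn-3-one
Conditions: activated MnO2 (excess), CH2Cl2, rt; stored cold and used soon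
Reagents that add atoms: none
Why: Oxidation of the propargylic alcohol with activated MnO2 is neutral, so the acid-triggered Meyer–Schuster rearrangement of the alkoxyalkynyl carbinol is avoided.

Step 4
Reactants: 10 phloroglucinol
Product: 12 2,4,6-trihydroxybenzene-1,3-dicarbaldehyde, via bis(iminium) chloride 11 (not isolated)
Conditions: POCl3 (2.4 equiv), DMF, dioxane, 0 °C → rt; then H2O, 60 °C
Reagents that add atoms: N,N-dimethylformamide CN(C)C=O; water O
Why: Vilsmeier–Haack formylation of the free triphenol, which is nucleophilic enough to be formylated twice, while the two acceptor groups then in place slow a third substitution.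

Step 5
Reactants: 12 2,4,6-trihydroxybenzene-1,3-dicarbaldehyde
Product: 13 2,4,6-tris(benzyloxy)benzene-1,3-dicarbaldehyde
Conditions: BnBr (3.6 equiv), K2CO3, DMF, 60 °C
Reagents that add atoms: benzyl bromide BrCc1ccccc1
Why: Williamson ether synthesis on the phenoxides, in which the two formyl groups lower the nucleophilicity of the ring carbons so that O-benzylation should prevail over C-benzylation.

Step 6
Reactants: 13 2,4,6-tris(benzyloxy)benzene-1,3-dicarbaldehyde, 14 methyl 3-oxopentanoate
Product: 16 dimethyl 2,2'-{[2,4,6-tris(benzyloxy)-1,3-phenylene]bis(methylene)}bis(3-oxopentanoate) (mixture of labile diastereomers), via bis-alkylidene keto ester 15 (not isolated)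
Conditions: 14 (2.4 equiv), piperidine (cat.), AcOH (cat.), toluene, Dean–Stark reflux; then Hantzsch ester (diethyl 1,4-dihydro-2,6-dimethylpyridine-3,5-dicarboxylate, 2.6 equiv), 80 °C
Reagents that add atoms: none
Why: Knoevenagel condensation at both formyl groups followed in the same flask by conjugate transfer hydrogenation of the alkylidene keto esters with the Hantzsch ester (reductive alkylation) attaches both arms without a 2,4,6-trialkoxybenzylic halide, and the two new alpha stereocentres are labile and disappear in steps 7 and 8.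

Step 7
Reactants: 16 dimethyl 2,2'-{[2,4,6-tris(benzyloxy)-1,3-phenylene]bis(methylene)}bis(3-oxopentanoate)
Product: 17 dimethyl 2,2'-{[2,4,6-tris(benzyloxy)-1,3-phenylene]bis(methylene)}bis(3-methoxypent-2-enoate) (E/Z mixture)
Conditions: HC(OMe)3, H2SO4 (cat.), MeOH, 50 °C
Reagents that add atoms: trimethyl orthoformate COC(OC)OC; methanol CO
Why: Acid-catalysed ketalisation and loss of methanol (enol ether formation, driven by the orthoformate as dehydrating agent) gives the beta-methoxy enoate; a beta,gamma-unsaturated or geometric isomer would serve equally, since all converge on the same extended enolate in step 8.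

Step 8
Reactants: 17 dimethyl 2,2'-{[2,4,6-tris(benzyloxy)-1,3-phenylene]bis(methylene)}bis(3-methoxypent-2-enoate)
Product: 19 1,3,5-tris(benzyloxy)-2,4-bis{3-methoxy-2-[methoxy(trimethylsilyloxy)methylidene]pent-3-en-1-yl}benzene (one geometric isomer drawn; mixture expected), via bis(lithium dienolate) 18 (not isolated)
Conditions: LiN(iPr)2 (2.4 equiv), THF, −78 °C; Me3SiCl (3 equiv), −78 → 0 °C; non-aqueous work-up, used at once
Reagents that add atoms: chlorotrimethylsilane C[Si](C)(C)Cl
Why: Deprotonation of the gamma methylene by LiN(iPr)2 gives the extended ester enolate, whose O-silylation gives the vinylogous silyl ketene acetal (1,3-dimethoxy-1-silyloxy diene) in both arms; the geometry of the new double bonds is immaterial for step 9.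

Step 9
Reactants: 19 1,3,5-tris(benzyloxy)-2,4-bis{3-methoxy-2-[methoxy(trimethylsilyloxy)methylidene]pent-3-en-1-yl}benzene, 9 1-(propan-2-yloxy)hex-1-yn-3-one
Product: 22 1,3,5-tris(benzyloxy)-2,4-bis{[3-butanoyl-2-hydroxy-6-methoxy-5-methyl-4-(propan-2-yloxy)phenyl]methyl}benzene, via bis-cycloadduct 20 (not isolated), via bis(aryl silyl ether) 21 (not isolated)
Conditions: 9 (2.6 equiv), ZnCl2 (1 M in Et2O, 0.5 equiv), activated 4 Å molecular sieves, CH2Cl2, −40 °C → rt; then 1 M HCl, THF, rt
Reagents that add atoms: none
Why: Proposed new method: ZnCl2 activates the ynone carbonyl, the diene terminus C5' (gamma carbon of the vinylogous silyl ketene acetal) attacks the alkoxy-bearing beta carbon C4', and the alpha carbon C3' of the resulting allenolate bonds to the oxocarbenium carbon C2', either within one asynchronous [4+2] transition state or as a Mukaiyama–Michael addition followed by ring closure, after which the mixed methyl silyl ketal at C2' ionises, C5'–H is lost and aqueous acid frees the C2' phenol. The closest known reaction type is the cycloaddition–aromatisation of 1,3-dimethoxy-1-silyloxybuta-1,3-dienes with ynones and alkynoates, which has not been shown with a beta-alkoxy ynone or with a diene substituted at both C1' and C5'. Each ring B closes as a six-membered carbocycle by [4+2] annulation of the four diene carbons with the two alkyne carbons, in the stepwise limit a 6-exo-trig attack of C3' on C2'. No stereocentre remains, because the sp3 centres C2' and C5' of adduct 20 are erased on aromatisation and the diene geometry is lost. The step needs head-to-tail regiochemistry, which the substrate secures by matched polarity (largest HOMO coefficient at C5', largest LUMO coefficient at C4') and by the fully substituted, shielded C1', which disfavours alpha attack, so that the butyryl group ends between C2' and C4' and para to the C6' methoxy group. The molecular sieves take up the methanol released by the first ring so that it cannot protonate the second ketene acetal arm.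

Step 10
Reactants: 22 1,3,5-tris(benzyloxy)-2,4-bis{[3-butanoyl-2-hydroxy-6-methoxy-5-methyl-4-(propan-2-yloxy)phenyl]methyl}benzene
Product: 23 1-[2,4,6-tris(benzyloxy)-3,5-bis{[3-butanoyl-2-hydroxy-6-methoxy-5-methyl-4-(propan-2-yloxy)phenyl]methyl}phenyl]butan-1-one
Conditions: PrCO2H (3 equiv), (CF3CO)2O (3 equiv), CH2Cl2, 0 °C → rt; then K2CO3, MeOH, rt
Reagents that add atoms: butanoic acid CCCC(=O)O
Why: Friedel–Crafts acylation by the mixed butanoic trifluoroacetic anhydride at C1 of ring A, the only unsubstituted aromatic carbon of the electron-rich rings (rings B are hexasubstituted), with mild methanolysis returning any C2' phenol ester.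

Step 11
Reactants: 23 1-[2,4,6-tris(benzyloxy)-3,5-bis{[3-butanoyl-2-hydroxy-6-methoxy-5-methyl-4-(propan-2-yloxy)phenyl]methyl}phenyl]butan-1-one
Product: 24 1-{3,5-bis[(3-butanoyl-2,4-dihydroxy-6-methoxy-5-methylphenyl)methyl]-2,4,6-trihydroxyphenyl}butan-1-one (CNP0264591.0)
Conditions: BCl3 (1 M in CH2Cl2, excess), C6HMe5 (excess), CH2Cl2, −78 → 0 °C; MeOH quench
Reagents that add atoms: none
Why: Lewis-acid ether cleavage in which BCl3 removes the three benzyl ethers (the benzyl cation is trapped by pentamethylbenzene) and ionises the two secondary isopropyl ethers, while the C6' methyl ethers, primary and without a neighbouring carbonyl group, should be retained.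

**Compound list**

1 | trichloroethylene | ClC=C(Cl)Cl | starting material
2 | propan-2-ol | CC(C)O | starting material
3 | potassium propan-2-olate | CC(C)[O-].[K+] | intermediate (not isolated)
4 | dichloroacetylene | ClC#CCl | intermediate (not isolated)
5 | (E)-1,2-dichloro-1-(propan-2-yloxy)ethene | CC(C)O/C(Cl)=C\Cl | intermediate
6 | butanal | CCCC=O | starting material
7 | lithium (propan-2-yloxy)ethynide | [Li]C#COC(C)C | intermediate (not isolated)
8 | 1-(propan-2-yloxy)hex-1-yn-3-ol (racemic) | CCCC(O)C#COC(C)C | intermediate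
9 | 1-(propan-2-yloxy)hex-1-yn-3-one | CCCC(=O)C#COC(C)C | intermediate
10 | phloroglucinol | Oc1cc(O)cc(O)c1 | starting material
11 | 1,1'-(2,4,6-trihydroxy-1,3-phenylene)bis(N,N-dimethylmethaniminium) dichloride | C[N+](C)=Cc1c(O)cc(O)c(C=[N+](C)C)c1O.[Cl-].[Cl-] | intermediate (not isolated)
12 | 2,4,6-trihydroxybenzene-1,3-dicarbaldehyde | O=Cc1c(O)cc(O)c(C=O)c1O | intermediate
13 | 2,4,6-tris(benzyloxy)benzene-1,3-dicarbaldehyde | O=Cc1c(OCc2ccccc2)cc(OCc2ccccc2)c(C=O)c1OCc1ccccc1 | intermediate
14 | methyl 3-oxopentanoate | CCC(=O)CC(=O)OC | starting material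
15 | dimethyl 2,2'-{[2,4,6-tris(benzyloxy)-1,3-phenylene]dimethanylylidene}bis(3-oxopentanoate) (E/Z mixture) | CCC(=O)C(C(=O)OC)=Cc1c(OCc2ccccc2)cc(OCc2ccccc2)c(C=C(C(=O)CC)C(=O)OC)c1OCc1ccccc1 | intermediate (not isolated)
16 | dimethyl 2,2'-{[2,4,6-tris(benzyloxy)-1,3-phenylene]bis(methylene)}bis(3-oxopentanoate) (labile diastereomers) | CCC(=O)C(Cc1c(OCc2ccccc2)cc(OCc2ccccc2)c(CC(C(=O)CC)C(=O)OC)c1OCc1ccccc1)C(=O)OC | intermediate
17 | dimethyl 2,2'-{[2,4,6-tris(benzyloxy)-1,3-phenylene]bis(methylene)}bis(3-methoxypent-2-enoate) (E/Z mixture) | CCC(OC)=C(Cc1c(OCc2ccccc2)cc(OCc2ccccc2)c(CC(C(=O)OC)=C(CC)OC)c1OCc1ccccc1)C(=O)OC | intermediate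
18 | dilithium bis-dienolate of 17 (each arm CH2–C[=C(OMe)OLi]–C(OMe)=CH–CH3) | C(c1ccccc1)Oc1cc(OCc2ccccc2)c(CC(C(OC)=CC)=C(OC)O[Li])c(OCc2ccccc2)c1CC(C(OC)=CC)=C(OC)O[Li] | intermediate (not isolated)
19 | 1,3,5-tris(benzyloxy)-2,4-bis{3-methoxy-2-[methoxy(trimethylsilyloxy)methylidene]pent-3-en-1-yl}benzene (Z at both double bonds of each arm as drawn; mixture expected) | C(c1ccccc1)Oc1cc(OCc2ccccc2)c(CC(/C(OC)=C/C)=C(\OC)O[Si](C)(C)C)c(OCc2ccccc2)c1CC(/C(OC)=C/C)=C(\OC)O[Si](C)(C)C | intermediate (key-step precursor)
20 | bis(cyclohexa-1,4-diene) adduct; each ring B has sp3 C2' (OMe, OSiMe3) and sp3 C5' (H, CH3), C1'=C6'(OMe) and C3'(butanoyl)=C4'(O-iPr); diastereomer mixture | C(c1ccccc1)Oc1cc(OCc2ccccc2)c(CC2=C(OC)C(C)C(OC(C)C)=C(C(=O)CCC)C2(OC)O[Si](C)(C)C)c(OCc2ccccc2)c1CC1=C(OC)C(C)C(OC(C)C)=C(C(=O)CCC)C1(OC)O[Si](C)(C)C | intermediate (not isolated)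
21 | bis(C2' trimethylsilyl ether) of 22 | C(c1ccccc1)Oc1cc(OCc2ccccc2)c(Cc2c(O[Si](C)(C)C)c(C(=O)CCC)c(OC(C)C)c(C)c2OC)c(OCc2ccccc2)c1Cc1c(O[Si](C)(C)C)c(C(=O)CCC)c(OC(C)C)c(C)c1OC | intermediate (not isolated)
22 | 1,3,5-tris(benzyloxy)-2,4-bis{[3-butanoyl-2-hydroxy-6-methoxy-5-methyl-4-(propan-2-yloxy)phenyl]methyl}benzene | C(c1ccccc1)Oc1cc(OCc2ccccc2)c(Cc2c(O)c(C(=O)CCC)c(OC(C)C)c(C)c2OC)c(OCc2ccccc2)c1Cc1c(O)c(C(=O)CCC)c(OC(C)C)c(C)c1OC | intermediate (key-step product)
23 | 1-[2,4,6-tris(benzyloxy)-3,5-bis{[3-butanoyl-2-hydroxy-6-methoxy-5-methyl-4-(propan-2-yloxy)phenyl]methyl}phenyl]butan-1-one | CCCC(=O)c1c(OCc2ccccc2)c(Cc2c(O)c(C(=O)CCC)c(OC(C)C)c(C)c2OC)c(OCc2ccccc2)c(Cc2c(O)c(C(=O)CCC)c(OC(C)C)c(C)c2OC)c1OCc1ccccc1 | intermediate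
24 | 1-{3,5-bis[(3-butanoyl-2,4-dihydroxy-6-methoxy-5-methylphenyl)methyl]-2,4,6-trihydroxyphenyl}butan-1-one (no stereocentres) | CCCC(=O)c1c(O)c(Cc2c(O)c(C(=O)CCC)c(O)c(C)c2OC)c(O)c(Cc2c(O)c(C(=O)CCC)c(O)c(C)c2OC)c1O | target

**Step count.** Total: 11 steps. Longest linear sequence: 8 steps (steps 4 to 11, from phloroglucinol 10); the ynone branch (steps 1 to 3) joins at step 9.

**Steps most likely to fail**

Step 9 (proposed new method). The donor-substituted ynone may be too weakly electrophilic for the crowded diene, so that the ketene acetal arms are protodesilylated before any C–C bond forms. The diene may also add 1,2 to the ketone carbonyl instead of to C4', or the second arm may be quenched after the first ring has formed. The fallback uses only known chemistry; it sets out from phloroglucinol 10 and returns to the route at target 24 by the classical methylene-bridge assembly.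
- Friedel–Crafts butyrylation of 10 (butyryl chloride, AlCl3, PhNO2–CH2Cl2) should give 1-(2,4,6-trihydroxyphenyl)butan-1-one F1.
- Nuclear C-methylation of F1 (MeI, NaOMe, MeOH) should give 1-(2,4,6-trihydroxy-3-methylphenyl)butan-1-one F2.
- Methylation of the non-chelated para hydroxyl (one equivalent of Me2SO4, K2CO3, acetone) should give 1-(2,6-dihydroxy-4-methoxy-3-methylphenyl)butan-1-one F3.
- Mannich aminomethylation at the last free ring carbon (CH2O, Me2NH, EtOH) should give 1-{3-[(dimethylamino)methyl]-2,6-dihydroxy-4-methoxy-5-methylphenyl}butan-1-one F4.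
- Heating two equivalents of F4 with F1 in dioxane should expel dimethylamine; the ortho-quinone methide so formed alkylates C3 and C5 of F1 and gives 24.

Step 10. The flanking benzyloxy groups may shield C1 so that acylation stalls at the C2' oxygen, and the acidic medium may cleave the diarylmethane links by ipso attack or remove benzyl groups early. The fallback reverses the order; it sets out from 22 and returns at 24. Global ether cleavage of 22 (BCl3, C6HMe5, CH2Cl2, −78 → 0 °C) should give 1,1'-{(2,4,6-trihydroxy-1,3-phenylene)bis[methylene(2,4-dihydroxy-6-methoxy-5-methyl-3,1-phenylene)]}di(butan-1-one) F5. Classical C-acylation of its free phloroglucinol ring A at the only open nuclear position (butyryl chloride, AlCl3, PhNO2–CH2Cl2, 0 °C → rt) then gives 24.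

Step 6. Condensation may be sluggish at the two formyl groups, each flanked by two benzyloxy groups and deactivated by three donors, and hydride transfer to the donor-substituted alkylidene may stay incomplete. The fallback replaces condensation and reduction by a cationic benzylation; it sets out from 13 and returns at 16. Reduction of 13 (NaBH4, THF–MeOH, 0 °C) should give [2,4,6-tris(benzyloxy)-1,3-phenylene]dimethanol F6. Lewis-acid-catalysed dehydrative C-benzylation of a large excess of 14 with F6 (Bi(OTf)3 cat., MeNO2–CH2Cl2, 0 °C → rt) then gives 16; the excess of keto ester intercepts the benzylic cation before it can attack C1 of another ring A.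

**Further compounds**

F1 | step 9 | 1-(2,4,6-trihydroxyphenyl)butan-1-one | CCCC(=O)c1c(O)cc(O)cc1O
F2 | step 9 | 1-(2,4,6-trihydroxy-3-methylphenyl)butan-1-one | CCCC(=O)c1c(O)cc(O)c(C)c1O
F3 | step 9 | 1-(2,6-dihydroxy-4-methoxy-3-methylphenyl)butan-1-one | CCCC(=O)c1c(O)cc(OC)c(C)c1O
F4 | step 9 | 1-{3-[(dimethylamino)methyl]-2,6-dihydroxy-4-methoxy-5-methylphenyl}butan-1-one | CCCC(=O)c1c(O)c(CN(C)C)c(OC)c(C)c1O
F5 | step 10 | 1,1'-{(2,4,6-trihydroxy-1,3-phenylene)bis[methylene(2,4-dihydroxy-6-methoxy-5-methyl-3,1-phenylene)]}di(butan-1-one) | Oc1cc(O)c(Cc2c(O)c(C(=O)CCC)c(O)c(C)c2OC)c(O)c1Cc1c(O)c(C(=O)CCC)c(O)c(C)c1OC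
F6 | step 6 | [2,4,6-tris(benzyloxy)-1,3-phenylene]dimethanol | OCc1c(OCc2ccccc2)cc(OCc2ccccc2)c(CO)c1OCc1ccccc1
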